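Readings and results come from a simulation for substances that don't exist, noise included.

Late in the red and amber runs the electrophile was still falling, so I asked how far a straight line would carry it to the time of this flask.

| flask | electrophile | nucleophile | free base | remark | time |
|---|---|---|---|---|---|
| red | 0.10 M | 1 equiv | 0.50 equiv | run made earlier |  |
| amber | 0.10 M | 1 equiv | 2 equiv | run made earlier |  |
| blue | 0.050 M | 1 equiv | 1 equiv | run made earlier |  |
| flask | 0.10 M | 1.00 equiv | 1.00 equiv |  | 4.0 d |

| run | time / d | electrophile / % | target / % |
|---|---|---|---|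
| red | 0.208 | 92.8 | 6.2 |
| red | 0.625 | 78.1 | 11.8 |
| red | 1.04 | 66.7 | 12.8 |
| red | 1.67 | 53.3 | 11.5 |
| red | 2.50 | 41.9 | 10.4 |
| red | 3.00 | 36.9 | 10.1 |
| amber | 0.208 | 91.7 | 5.7 |
| amber | 0.625 | 78.0 | 11.5 |
| amber | 1.04 | 66.3 | 11.5 |
| amber | 1.67 | 51.9 | 12.6 |
| amber | 2.50 | 42.0 | 10.7 |
| amber | 3.00 | 35.8 | 9.7 |
| blue | 0.250 | 95.3 | 4.0 |
| blue | 0.500 | 91.0 | 6.0 |
| blue | 0.833 | 85.0 | 9.7 |
| blue | 1.67 | 71.8 | 12.2 |
| blue | 3.00 | 56.9 | 11.7 |

(scatter of a reading: 0.5 percentage points)

- a species is counted by the electrophile in it: one side product counts as two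
- steps thought possible: electrophile + nucleophile -> acid set free + target; nucleophile + acid set free <-> protonated nucleophile; acid set free + free base <-> salt of the base; electrophile + target -> side product
- the earlier runs do not show how much of nucleophile is bound; that part of a forecast is a guess

1. part of the electrophile that has reacted at 4.0 d
2. share of the unused nucleophile that is free and not bound as protonated nucleophile, at 4.0 d

At 3.00 d red held 36.9 % of its electrophile and amber 35.8 %, though red had a quarter of amber's free base. That gap is 1.1 percentage points against a scatter of 0.5 points. So I took the flask, whose free base lies between theirs, as their mean.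

Nucleophile and electrophile were charged equally, so I used the second-order plot: the ratio of charged to present c(electrophile). At 3.00 d the mean ratio was 2.75. It began at 1, so on average it rose 0.584 d⁻¹. Carried on to 4.0 d, that gave 70.0 % reacted.

The weak link was that average rise, since a curve need not rise evenly. So I reforged it with the late climb, the daily rise of the ratio from 1.67 d to 3.00 d. It came to 0.639 d⁻¹. That gave 70.5 %, a shift of 0.50 points. I committed to this. For fr I had no reckoning, as the runs do not show the bound nucleophile.

The forecast gave 71 % (68 % to 74 %) and 38 % (27 % to 62 %), saying: “Each acid therefore seems to tie up a nucleophile, despite the base.” Its c stands 0.50 points above mine.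

The flask gave 70.9 % reacted, with 40.3 % of the unused nucleophile free.

    electrophile + nucleophile → acid set free + target (k = 0.00248 L mol⁻¹ min⁻¹)
    nucleophile + acid set free ⇌ protonated nucleophile, settled at all times (K = 3000 L mol⁻¹)
    acid set free + free base ⇌ salt of the base (K = 5800 L mol⁻¹, k = 0.0222 L mol⁻¹ min⁻¹)
    electrophile + target → side product (k = 0.0101 L mol⁻¹ min⁻¹)

At 4.00 d the flask's unbound nucleophile, 24 % of its charge, stood lower than its unbound free base, 97 %. From 2.00 d to 4.00 d the flask's own climb was 0.678 d⁻¹, against the 0.639 d⁻¹ I read from red and amber between 1.67 d and 3.00 d. Carried to the neighbouring flask with 2.50 equiv of free base, my climb leaves 29.5 % electrophile, and that flask holds 28.5 %.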